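**Retrosynthetic overview**
1. The two formyl groups are removed first (twofold Vilsmeier–Haack formylation), then the C4' hydrogen and isobutyl group (hydrogenation of a 4'-isobutyl-2'H-chromene made from a spiro chroman-4'-one and an isobutyl organometallic).
2. The pyranone ring is cut at C2–C3' and at O1'–C8a': aldol addition of the enolate of 2,4,6-trifluoroacetophenone to the exo face of camphenilone, then SNAr ring closure by the endo alkoxide.
3. Camphenilone is cut at C1–C7 of the bicyclo[2.2.1]heptane (the bridgehead beside C2 to the one-carbon bridge): intramolecular enolate alkylation of a cyclohexanone bearing CH2OTs, whose single stereocenter (later C4) comes from an asymmetric conjugate addition to 2-methylcyclohexenone.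
4. Enabling feature: the quaternary gem-dimethyl carbon C3 beside C2 in the six-membered ring C1–C2–C3–C4–C5–C6 that C7 bridges from C4 to C1. Before the key step it leaves C1 as the only enolisable carbon; afterwards both α-carbons (bridgehead C1, quaternary C3) are non-enolisable, so the C2 ketone is a clean acceptor that hands its own oxygen, endo, to the arene.
5. Ring order: cyclohexane ring (purchased) → norbornane by the C1–C7 bond → pyranone ring onto the purchased arene; stereochemical relay C4 → C1 → C2 → C4'.

Key step: step 4

Remark: the target is read as (1R,2R,4S,4'S): at the spiro carbon C2 the ring oxygen is endo and C3' is exo on the norbornane, and the isobutyl group at C4' is cis to C3 across the pyran ring; norbornane atoms carry plain locants and chromane atoms primed locants throughout.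

Step 1
Reactants: 1 2-methylcyclohex-2-en-1-one
Product: 3 (S)-2,2-dimethyl-3-vinylcyclohexan-1-one, via bromomagnesium enolate 2 (not isolated)
Conditions: CH2=CHMgBr, CuBr·SMe2 (5 mol %), Taniaphos-type ferrocenyl diphosphine (6 mol %, enantiomer chosen for 3S), Et2O, −60 °C; then MeI, DMPU, −60 → 25 °C
Reagents that add atoms: vinylmagnesium bromide C=C[Mg]Br; iodomethane CI
Why: Copper-catalysed asymmetric conjugate addition of a Grignard reagent to an α-substituted cyclic enone followed by C-alkylation of the regiodefined magnesium enolate, in which the chiral diphosphine–copper complex selects the enone face at C3 and the methylation at C2 makes that carbon quaternary and non-stereogenic.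

Step 2
Reactants: 3 (S)-2,2-dimethyl-3-vinylcyclohexan-1-one
Product: 5 (R)-3-(hydroxymethyl)-2,2-dimethylcyclohexan-1-one, via keto aldehyde 4 (not isolated)
Conditions: O3, CH2Cl2, −78 °C; PPh3, −78 → 0 °C; then NaBH4, EtOH, −78 °C
Reagents that add atoms: ozone [O-][O+]=O
Why: Ozonolysis with phosphine work-up cleaves the vinyl group to the aldehyde, which NaBH4 in ethanol at −78 °C should reduce much faster than the hindered α,α-dimethyl ketone (chemoselective carbonyl reduction), while the stereocenter is untouched (S becomes R only through the priority rules) and the enolisable aldehyde is not isolated so that it cannot epimerise.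

Step 3
Reactants: 5 (R)-3-(hydroxymethyl)-2,2-dimethylcyclohexan-1-one
Product: 6 [(1R)-2,2-dimethyl-3-oxocyclohexyl]methyl 4-methylbenzenesulfonate
Conditions: TsCl, Et3N, DMAP (cat.), CH2Cl2, 0 °C
Reagents that add atoms: 4-toluenesulfonyl chloride Cc1ccc(cc1)S(Cl)(=O)=O
Why: Sulfonylation of the primary alcohol under amine conditions that do not enolise the ketone, so the leaving group is installed without premature cyclisation and without change at the stereocenter.

Step 4
Reactants: 6 [(1R)-2,2-dimethyl-3-oxocyclohexyl]methyl 4-methylbenzenesulfonate; 7 1-(2,4,6-trifluorophenyl)ethan-1-one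
Product: 12 (1R,2R,4S)-5',7'-difluoro-3,3-dimethylspiro[bicyclo[2.2.1]heptane-2,2'-chroman]-4'-one, via potassium enolate 8 (not isolated), via camphenilone 9 (not isolated), via lithium enolate 10 (not isolated), via lithium aldolate 11 (not isolated)
Conditions: 6, KN(SiMe3)2 (1.05 equiv), THF, −78 → 25 °C; separately 7, LiN(SiMe3)2, THF, −78 °C; first solution added to the second at −78 °C, then −78 → 25 °C
Reagents that add atoms: none
Why: KN(SiMe3)2 can deprotonate 6 only at the ring CH2 beside the carbonyl (the future bridgehead C1), because the other α-carbon is the quaternary CMe2 carbon, which also shuts off the cyclopropane closure normal for γ-sulfonyloxy ketones; enolate 8 then displaces the tosylate at the future C7 in an intramolecular SN2 C-alkylation, the classical keto tosylate route to bridged bicyclic ketones. This closure of the five-membered ring C1–C6–C5–C4–C7 is 5-(enolexo)-exo-tet through the boat conformer with axial CH2OTs; O-alkylation would need a bridgehead enol ether and is excluded, and the new center C1 is dictated by C4 because the one-carbon bridge can only span the ring cis. Camphenilone 9 has no enolisable hydrogen, so the lithium enolate 10 can only add to its carbonyl (aldol addition), and it should do so from the exo face, as hydride and organometallic reagents do with 3,3-dimethylnorbornan-2-ones, which sets C2 with C3' exo and oxygen endo. The endo alkoxide 11 then closes the pyranone ring by addition–elimination (SNAr, six-membered ring closure at the ortho C–F carbon through a Meisenheimer adduct), activated by the ortho carbonyl group and the two other fluorines, and this forms the aryl–oxygen bond without breaking the C2–O bond. The step needs regioselective enolisation, C- over O-alkylation, exo facial selectivity and capture of the aldolate before retro-aldol cleavage: the CMe2 carbon, Bredt strain, the shape of the norbornane and the irreversible loss of fluoride secure these in turn. Running both stages in one flask also avoids isolating the volatile ketone 9.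

Step 5
Reactants: 12 (1R,2R,4S)-5',7'-difluoro-3,3-dimethylspiro[bicyclo[2.2.1]heptane-2,2'-chroman]-4'-one
Product: 13 (1R,2R,4S)-5',7'-bis(benzyloxy)-3,3-dimethylspiro[bicyclo[2.2.1]heptane-2,2'-chroman]-4'-one
Conditions: BnOH, NaH, DMF, 0 → 60 °C
Reagents that add atoms: benzyl alcohol OCc1ccccc1
Why: Twofold nucleophilic aromatic substitution (SNAr through Meisenheimer adducts) of the fluorides at C5' and C7', ortho and para to the C4' carbonyl group, by sodium benzyloxide, in which no stereocenter takes part and a reversible enolate ring-opening of the pyranone, should it occur, is expected to reclose to the same isomer with the larger CH2 group exo.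

Step 6
Reactants: 13 (1R,2R,4S)-5',7'-bis(benzyloxy)-3,3-dimethylspiro[bicyclo[2.2.1]heptane-2,2'-chroman]-4'-one
Product: 15 (1R,2S,4S)-5',7'-bis(benzyloxy)-3,3-dimethyl-4'-(2-methylpropyl)spiro[bicyclo[2.2.1]heptane-2,2'-chromene], via tertiary alcohol 14 (not isolated)
Conditions: i-BuLi, CeCl3, THF, −78 °C; aq NH4Cl; then PPTS (10 mol %), toluene, 40 °C
Reagents that add atoms: isobutyllithium [Li]CC(C)C
Why: 1,2-Addition of the weakly basic organocerium reagent to the hindered, enolisable aryl ketone followed by acid-catalysed E1 dehydration of the tertiary benzylic alcohol to the conjugated chromene, which erases the C4' center of 14 (an exocyclic alkene isomer would converge in step 7) while C2 keeps its geometry and changes only its descriptor.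

Step 7
Reactants: 15 (1R,2S,4S)-5',7'-bis(benzyloxy)-3,3-dimethyl-4'-(2-methylpropyl)spiro[bicyclo[2.2.1]heptane-2,2'-chromene]
Product: 16 (1R,2R,4S,4'S)-3,3-dimethyl-4'-(2-methylpropyl)spiro[bicyclo[2.2.1]heptane-2,2'-chromane]-5',7'-diol
Conditions: H2 (4 atm), Pd/C (10 % Pd on carbon), EtOAc–EtOH, 25 °C
Reagents that add atoms: none
Why: Heterogeneous syn hydrogenation of the styrene-type double bond with concurrent hydrogenolysis of both benzyl ethers, in which C4' is set by delivery of hydrogen to the alkene face that carries only the bridgehead C1–H, opposite the CMe2 carbon whose exo methyl group lies over C3', so that the isobutyl group ends up cis to C3.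

Step 8
Reactants: 16 (1R,2R,4S,4'S)-3,3-dimethyl-4'-(2-methylpropyl)spiro[bicyclo[2.2.1]heptane-2,2'-chromane]-5',7'-diol
Product: 17 (1R,2R,4S,4'S)-5',7'-dihydroxy-3,3-dimethyl-4'-(2-methylpropyl)spiro[bicyclo[2.2.1]heptane-2,2'-chromane]-6',8'-dicarbaldehyde
Conditions: POCl3, DMF, MeCN, 0 → 25 °C; then aq NaOAc, 40 °C
Reagents that add atoms: N,N-dimethylformamide CN(C)C=O; water O
Why: Twofold Vilsmeier–Haack formylation at C6' and C8', the only free positions of the phloroglucinol-type ring and both ortho or para to its three oxygens, with acetate-buffered hydrolysis of the bis-iminium salt so that no strong acid meets the tertiary spiro ether and no stereocenter is affected.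

**Compound list**
1 | 2-methylcyclohex-2-en-1-one | CC1=CCCCC1=O | starting material
2 | bromomagnesium (S)-2-methyl-3-vinylcyclohex-1-en-1-olate | C=C[C@@H]1CCCC(O[Mg]Br)=C1C | intermediate
3 | (S)-2,2-dimethyl-3-vinylcyclohexan-1-one | O=C1CCC[C@@H](C=C)C1(C)C | intermediate
4 | (R)-2,2-dimethyl-3-oxocyclohexane-1-carbaldehyde | O=C1CCC[C@@H](C=O)C1(C)C | intermediate
5 | (R)-3-(hydroxymethyl)-2,2-dimethylcyclohexan-1-one | O=C1CCC[C@@H](CO)C1(C)C | intermediate
6 | [(1R)-2,2-dimethyl-3-oxocyclohexyl]methyl 4-methylbenzenesulfonate | O=C1CCC[C@@H](COS(=O)(=O)c2ccc(C)cc2)C1(C)C | intermediate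
7 | 1-(2,4,6-trifluorophenyl)ethan-1-one | CC(=O)c1c(F)cc(F)cc1F | starting material
8 | potassium (R)-6,6-dimethyl-5-[(tosyloxy)methyl]cyclohex-1-en-1-olate | [K+].[O-]C1=CCC[C@@H](COS(=O)(=O)c2ccc(C)cc2)C1(C)C | intermediate
9 | (1R,4S)-3,3-dimethylbicyclo[2.2.1]heptan-2-one (camphenilone) | O=C1[C@@H]2CC[C@@H](C2)C1(C)C | intermediate
10 | lithium 1-(2,4,6-trifluorophenyl)ethen-1-olate | [Li+].[O-]C(=C)c1c(F)cc(F)cc1F | intermediate
11 | lithium (1R,2R,4S)-3,3-dimethyl-2-[2-oxo-2-(2,4,6-trifluorophenyl)ethyl]bicyclo[2.2.1]heptan-2-olate (oxygen endo) | [Li+].O=C(C[C@@]1([O-])[C@@H]2CC[C@@H](C2)C1(C)C)c1c(F)cc(F)cc1F | intermediate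
12 | (1R,2R,4S)-5',7'-difluoro-3,3-dimethylspiro[bicyclo[2.2.1]heptane-2,2'-chroman]-4'-one | O=C1C[C@@]2(Oc3cc(F)cc(F)c31)[C@@H]1CC[C@@H](C1)C2(C)C | intermediate
13 | (1R,2R,4S)-5',7'-bis(benzyloxy)-3,3-dimethylspiro[bicyclo[2.2.1]heptane-2,2'-chroman]-4'-one | O=C1C[C@@]2(Oc3cc(OCc4ccccc4)cc(OCc4ccccc4)c31)[C@@H]1CC[C@@H](C1)C2(C)C | intermediate
14 | (1R,2R,4S)-5',7'-bis(benzyloxy)-3,3-dimethyl-4'-(2-methylpropyl)spiro[bicyclo[2.2.1]heptane-2,2'-chroman]-4'-ol (either C4' epimer) | CC(C)CC1(O)C[C@@]2(Oc3cc(OCc4ccccc4)cc(OCc4ccccc4)c31)[C@@H]1CC[C@@H](C1)C2(C)C | intermediate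
15 | (1R,2S,4S)-5',7'-bis(benzyloxy)-3,3-dimethyl-4'-(2-methylpropyl)spiro[bicyclo[2.2.1]heptane-2,2'-chromene] (same geometry at C2 as in 13) | CC(C)CC1=C[C@@]2(Oc3cc(OCc4ccccc4)cc(OCc4ccccc4)c31)[C@@H]1CC[C@@H](C1)C2(C)C | intermediate
16 | (1R,2R,4S,4'S)-3,3-dimethyl-4'-(2-methylpropyl)spiro[bicyclo[2.2.1]heptane-2,2'-chromane]-5',7'-diol | CC(C)C[C@H]1C[C@@]2(Oc3cc(O)cc(O)c31)[C@@H]1CC[C@@H](C1)C2(C)C | intermediate
17 | (1R,2R,4S,4'S)-5',7'-dihydroxy-3,3-dimethyl-4'-(2-methylpropyl)spiro[bicyclo[2.2.1]heptane-2,2'-chromane]-6',8'-dicarbaldehyde | CC(C)C[C@H]1C[C@@]2(Oc3c(C=O)c(O)c(C=O)c(O)c31)[C@@H]1CC[C@@H](C1)C2(C)C | target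

**Step count and risks**
Total steps: 8. Longest linear sequence: 8 steps (1 to 17; ketone 7 is purchased and enters at step 4).

Steps most likely to fail:

1. Step 1. The copper-catalysed transfer of an sp2 vinyl group to an α-substituted enone may proceed with low enantiofacial discrimination, since vinyl Grignard reagents are poorer partners than primary alkyl ones; 3 and then 5 would be enantiomerically impure. The fallback sets out from 5 and returns to 5. The conjugate addition is run without reliance on the chiral ligand, and the scalemic or racemic 5 is esterified with (S)-2-methoxy-2-phenylacetic acid (DCC, DMAP, CH2Cl2). This gives the diastereomeric esters [(1R)-2,2-dimethyl-3-oxocyclohexyl]methyl (2S)-2-methoxy-2-phenylacetate F1 and [(1S)-2,2-dimethyl-3-oxocyclohexyl]methyl (2S)-2-methoxy-2-phenylacetate F2, which are separated by crystallisation or chromatography. Methanolysis of F1 (K2CO3, MeOH) returns enantiopure 5, a classical resolution in place of asymmetric catalysis.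

2. Step 4. The aldol addition to the crowded carbonyl group may reverse (retro-aldol cleavage) faster than the alkoxide closes the ring, or the enolate may be consumed by intermolecular substitution of aryl fluoride. The fallback sets out from 9 and returns to 12. Ketone 9 is isolated after the KN(SiMe3)2 stage and treated with the lithium enolate of N-methoxy-N-methylacetamide (LiN(i-Pr)2, THF, −78 °C). This amide enolate addition is much less reversible and should follow the same exo attack, giving 2-[(1R,2R,4S)-2-hydroxy-3,3-dimethylbicyclo[2.2.1]heptan-2-yl]-N-methoxy-N-methylacetamide F3. 2,4,6-Trifluorophenyllithium (from 1,3,5-trifluorobenzene and n-BuLi, THF, −78 °C) converts this Weinreb amide into 2-[(1R,2R,4S)-2-hydroxy-3,3-dimethylbicyclo[2.2.1]heptan-2-yl]-1-(2,4,6-trifluorophenyl)ethan-1-one F4. NaH in THF at 0 °C then closes the ring by SNAr to 12.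

3. Step 7. Facial discrimination on the catalyst surface may be poor, and reduction of the hindered trisubstituted alkene slow, so that the C4' epimer forms as well. The fallback sets out from 15 and returns to 16. Homogeneous hydrogenation under catalyst control with a chiral iridium phosphinooxazoline complex [Ir(cod)(L)][B(C6H3(CF3)2)4] (H2, CH2Cl2), the ligand enantiomer chosen to deliver hydrogen to the required face, should give (1R,2R,4S,4'S)-5',7'-bis(benzyloxy)-3,3-dimethyl-4'-(2-methylpropyl)spiro[bicyclo[2.2.1]heptane-2,2'-chromane] F5. Hydrogenolysis of the benzyl ethers (H2, Pd/C, EtOAc) then returns 16.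

Further compounds
F1 | step 1 | [(1R)-2,2-dimethyl-3-oxocyclohexyl]methyl (2S)-2-methoxy-2-phenylacetate | O=C1CCC[C@@H](COC(=O)[C@@H](OC)c2ccccc2)C1(C)C
F2 | step 1 | [(1S)-2,2-dimethyl-3-oxocyclohexyl]methyl (2S)-2-methoxy-2-phenylacetate | O=C1CCC[C@H](COC(=O)[C@@H](OC)c2ccccc2)C1(C)C
F3 | step 4 | 2-[(1R,2R,4S)-2-hydroxy-3,3-dimethylbicyclo[2.2.1]heptan-2-yl]-N-methoxy-N-methylacetamide | CON(C)C(=O)C[C@@]1(O)[C@@H]2CC[C@@H](C2)C1(C)C
F4 | step 4 | 2-[(1R,2R,4S)-2-hydroxy-3,3-dimethylbicyclo[2.2.1]heptan-2-yl]-1-(2,4,6-trifluorophenyl)ethan-1-one | O=C(C[C@@]1(O)[C@@H]2CC[C@@H](C2)C1(C)C)c1c(F)cc(F)cc1F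
F5 | step 7 | (1R,2R,4S,4'S)-5',7'-bis(benzyloxy)-3,3-dimethyl-4'-(2-methylpropyl)spiro[bicyclo[2.2.1]heptane-2,2'-chromane] | CC(C)C[C@H]1C[C@@]2(Oc3cc(OCc4ccccc4)cc(OCc4ccccc4)c31)[C@@H]1CC[C@@H](C1)C2(C)C
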